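Assumption: the two isomeric tetramethoxybenzenes 1 and 6 are treated as purchasable starting materials; the target is achiral, so no configuration has to be assumed.

## Analysis of the target

The target 7 is a fully O-methylated flavone. It is a 4H-chromen-4-one in which the benzo ring A carries methoxy groups at C5, C7 and C8, the pyran-4-one ring C carries only C3–H, and C2 is bonded to C1' of ring B, a 2',3',4',5'-tetramethoxyphenyl group. There is no stereocentre, and the C2–C1' bond has only one ortho substituent (2'-OMe), so it is not a stereogenic axis and the molecule is achiral. The whole problem is therefore one of connectivity and regiochemistry. Ring A must come out as the 5,7,8-isomer and not the 5,6,7-isomer; both arise from the same tetraoxygenated benzene, depending on which of two ortho oxygens becomes O1. The feature the route exploits is the bond C2–C1' between ring C and ring B. Once that bond is removed, ring B has only two C–H bonds (C1'–H and C6'–H), related by a mirror plane, and C2 of ring C is the β-carbon of a vinylogous ester. The sensitive points are the 5-OMe group peri to C4=O (cleaved by Lewis acids and hydrogen halides), C2 (attacked by hydroxide or alkoxide with opening of ring C), and the two electron-rich arenes (easily halogenated or oxidised).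

## Retrosynthetic reasoning

Disconnection 1, C2–C1' (7 to 5 and 6). The single C–C bond joining ring C to ring B is cut, down to two C–H bonds and not to a halide and an organometal. The ring B fragment is then 6, whose two C–H bonds (C5–H and C6–H) are equivalent by symmetry and each lie ortho to one methoxy group and para to another. Any aryl–metal species formed from 6 by C–H cleavage therefore has exactly the 2,3,4,5-tetramethoxyphenyl connectivity of ring B. The ring A/C fragment is chromone 5, whose C2 is the carbon to which an aryl–palladium bond adds. The gain is full convergence with no aldehyde, acid, halide, boron or alkyne on ring B, and the ring A regiochemistry is settled on a small compound before the coupling. The forward reaction has to cleave a C–H bond of 6, deliver the aryl group to C2 and not C3 of 5, leave C6–H of ring A alone and stop after one arylation.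

Disconnection 2, O1–C2 and C2–C3 (5 to 3). Without its aryl group, C2 is a single carbon at the oxidation level of formic acid. Cutting it out leaves the ortho-hydroxyacetophenone 3. In the forward sense the acetyl methyl group condenses with a one-carbon amide acetal to the enaminone 4, and acid closes ring C by attack of the phenol oxygen on the β-carbon with loss of the amine. No oxidation step is needed, because C2 arrives at the right oxidation level.

Disconnection 3, C4–C4a and the 2'-O–CH3 bond (3 to 1). Removing the acetyl group and restoring the methyl ether gives 1, which is symmetric and has two equivalent C–H bonds, so acylation can give only the ketone 2. One of the two ortho ethers of 2 then has to be cleaved: the 2'-OMe group (flanked by the acyl carbon and 3'-OMe) and not the 6'-OMe group (flanked by the acyl carbon and 5'-H). A Friedel–Crafts acylation with chelation-controlled ether cleavage in one flask does both, and this is the point where the 5,7,8 against 5,6,7 decision is made.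

## Alternatives that were turned down

Alternative 1: the textbook disconnection cuts O1–C2 and C2–C3 with ring B already attached to the C2 carbon. The forward key step is a Claisen–Schmidt condensation of 3 with 2,3,4,5-tetramethoxybenzaldehyde A1 to the 2'-hydroxychalcone A2, followed by oxidative cyclisation with iodine in dimethyl sulfoxide. It was turned down for these reasons:
- Ring B must first be functionalised as A1 (one formylation step from 6), the C–C bond-forming step builds only an open chain, and ring C needs a separate oxidation, so the sequence is five steps where three suffice.
- The acetyl group of 3 sits between two ortho substituents and in a hydrogen bond, so its enolate, formed next to a phenoxide, is a hindered and deactivated nucleophile.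
- The oxidative closure generates hydrogen iodide at high temperature next to a methoxy group peri to the carbonyl and two electron-rich rings, so ether cleavage and ring iodination are built-in risks.
- It is the route most chemists would draw first.

Alternative 2: C4 is taken out as carbon monoxide, cutting C4–C4a, C3–C4 and O1–C2. The forward key step is a palladium-catalysed carbonylative Sonogashira coupling of 2-iodo-3,5,6-trimethoxyphenol A3 with 1-ethynyl-2,3,4,5-tetramethoxybenzene A4, giving the ynone A5, which closes to ring C in the same flask. It was turned down for these reasons:
- A3 would have to come from iodination of 2,3,5-trimethoxyphenol A6 ortho to the hydroxyl group, in competition with the position flanked by two methoxy groups. The ring A regiochemistry is thus not avoided but moved to an electrophilic substitution with no chelation to steer it.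
- A4 costs about three steps from 6.
- Oxidative addition into an electron-rich aryl iodide flanked by OH and OMe is slow.
- A5 can close 5-exo as well as 6-endo.
- The count is seven steps or more.

Alternative 3: C4–C4a is cut (intramolecular Friedel–Crafts acylation) together with O1–C2 (aryl vinyl ether formation). The forward sequence is conjugate addition of A6 to ethyl 3-(2,3,4,5-tetramethoxyphenyl)propiolate A7, saponification to the β-aryloxyacrylic acid A8, and cyclodehydration with Eaton's reagent onto the one free ortho position of the phenol ring. Its attraction is that the ring A regiochemistry is unambiguous. It was turned down for these reasons: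
- A6 is not a catalogue compound and needs about four steps, and A7 needs about three from 6.
- The key step is the harshest of the route: a strong acid at elevated temperature acts on seven aryl methyl ethers, one of which becomes peri to the new carbonyl.
- The acylium ion can also close onto C6' of ring B to a five-membered ring.
- The count is eight steps or more.

Key step: step 3

## Route

Step 1
Reactants: 1 1,2,3,5-tetramethoxybenzene
Product: 3 2'-hydroxy-3',4',6'-trimethoxyacetophenone, via tetramethoxyacetophenone 2 (not isolated)
Conditions: AcCl (1.2 equiv), AlCl3 (2.5 equiv), Et2O, 0 °C to reflux; then ice/aq. HCl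
Reagents that add atoms: acetyl chloride, CC(Cl)=O
Why: Friedel–Crafts acylation can occur only at the two equivalent C–H positions of 1 and gives 2; AlCl3 chelated between the ketone and an ortho oxygen then cleaves one ortho O–CH3 bond by chloride attack on the methyl group. The 2'-OMe group is forced out of the ring plane by its two neighbours (acyl carbon and 3'-OMe), is more basic and relieves strain on cleavage, so it should be lost in preference to the in-plane 6'-OMe group; the chelated aluminium phenoxide then protects the product from further cleavage.

Step 2
Reactants: 3 2'-hydroxy-3',4',6'-trimethoxyacetophenone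
Product: 5 5,7,8-trimethoxychromone, via enaminone 4 (not isolated)
Conditions: Me2NCH(OMe)2 (3 equiv), toluene, 100 °C; evaporate; then conc. HCl, CH2Cl2, 40 °C
Reagents that add atoms: N,N-dimethylformamide dimethyl acetal, COC(OC)N(C)C
Why: Condensation of the acetyl methyl group with the amide acetal gives the (E)-enaminone 4, a vinylogous amide; acid then promotes addition of the phenol oxygen to the β-carbon and loss of dimethylamine (addition–elimination), which closes ring C. This enaminone route to C2-unsubstituted chromones is standard for 2'-hydroxyacetophenones and needs no oxidation step.

Step 3
Reactants: 5 5,7,8-trimethoxychromone; 6 1,2,3,4-tetramethoxybenzene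
Product: 7 5,7,8-trimethoxy-2-(2,3,4,5-tetramethoxyphenyl)-4H-chromen-4-one (the target)
Conditions: Pd(OCOCF3)2 (10 mol %), AgOAc (3 equiv), CsOPiv (caesium pivalate, 1 equiv), 6 (8 equiv, molten, excess recovered), PivOH, 110 °C
Reagents that add atoms: none
Why: In pivalic acid the divalent palladium carboxylate cleaves one of the two equivalent C–H bonds of 6 by concerted metalation–deprotonation, with pivalate as the internal base, giving a 2,3,4,5-tetramethoxyphenyl–palladium species. This adds syn across C2=C3 of 5 with the aryl group going to C2, which is β to C4=O and α to O1 so that enone and enol ether polarisation agree, and palladium going to C3 as a palladium enolate. Passage through the oxygen-bound enolate brings palladium syn to C2–H, β-hydride elimination restores the C2=C3 bond, and AgOAc reoxidises the zerovalent palladium. The closest known reaction type is the palladium-catalysed twofold C–H (Fujiwara–Moritani, dehydrogenative Heck) C2-arylation of chromones with simple arenes under silver carboxylate and pivalate conditions. No ring is closed and no stereocentre is formed. Site selectivity on 6 is not an issue because it has only one kind of C–H bond, and C2 over C3 on 5 follows from the insertion polarity. C6–H of ring A should stay untouched because it is flanked by two methoxy groups on a ring whose oxygen lone pairs are drawn into C4=O, and because 6 is present in large excess. A second arylation is disfavoured because in 7 C6'–H lies ortho to the chromone, C3–H is shielded by the new aryl group and C2 has no hydrogen left.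

## Compound list

1 | 1,2,3,5-tetramethoxybenzene | COc1cc(OC)c(OC)c(OC)c1 | starting material
2 | 1-(2,3,4,6-tetramethoxyphenyl)ethan-1-one (2',3',4',6'-tetramethoxyacetophenone) | CC(=O)c1c(OC)cc(OC)c(OC)c1OC | intermediate (not isolated)
3 | 1-(2-hydroxy-3,4,6-trimethoxyphenyl)ethan-1-one (2'-hydroxy-3',4',6'-trimethoxyacetophenone) | CC(=O)c1c(OC)cc(OC)c(OC)c1O | intermediate
4 | (E)-3-(dimethylamino)-1-(2-hydroxy-3,4,6-trimethoxyphenyl)prop-2-en-1-one | CN(C)/C=C/C(=O)c1c(OC)cc(OC)c(OC)c1O | intermediate (not isolated)
5 | 5,7,8-trimethoxy-4H-chromen-4-one (5,7,8-trimethoxychromone) | O=c1ccoc2c(OC)c(OC)cc(OC)c12 | intermediate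
6 | 1,2,3,4-tetramethoxybenzene | COc1ccc(OC)c(OC)c1OC | starting material
7 | 5,7,8-trimethoxy-2-(2,3,4,5-tetramethoxyphenyl)-4H-chromen-4-one | COc1cc(-c2cc(=O)c3c(OC)cc(OC)c(OC)c3o2)c(OC)c(OC)c1OC | target

## Step count and risk

Total step count: 3. Longest linear sequence: 3 steps (1 to 3 to 5 to 7); 6 enters in step 3.

Step 3 (key step). The most likely failure is that oxidative self-coupling and silver-mediated one-electron oxidation of the very electron-rich arene 6 consume oxidant and catalyst before insertion into 5 takes place. The ortho methoxy group next to the palladated carbon also slows the insertion, and the arene is used well below solvent quantities. Competing palladation of ring A at C6–H is the second concern.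

The fallback sets out from 5 and 6 and comes back to the route at 7. Compound 6 is lithiated at C5 (n-BuLi, TMEDA, THF, 0 °C), quenched with B(OiPr)3 and hydrolysed to (2,3,4,5-tetramethoxyphenyl)boronic acid F1. F1 is added to 5 in a conjugate addition catalysed by Pd(OCOCF3)2 with 2,2'-bipyridine (AcOH/THF/H2O, 60 °C) to give racemic 5,7,8-trimethoxy-2-(2,3,4,5-tetramethoxyphenyl)chroman-4-one F2. F2 is dehydrogenated with catalytic I2 in DMSO at 120 °C to 7. This replaces the C–H cleavage of the arene by a transmetalation and separates bond formation from dehydrogenation.

Step 1. The most likely failure is cleavage of the wrong ortho ether, or of a second ether next to the new phenoxide under forcing conditions, which would carry the 5,6,7 pattern or a diol through the route. The outcome can be checked on 3 by NOE: 5'-H should show contacts to two methoxy groups.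

No numbered compound can serve as the start of a regiochemically unambiguous fallback, because in 1 the oxygens to be told apart are still equivalent. The fallback therefore sets out from purchasable 3-hydroxy-4,5-dimethoxybenzaldehyde F3 and comes back to the route at 3. F3 is benzylated (BnBr, K2CO3, DMF) to 3-(benzyloxy)-4,5-dimethoxybenzaldehyde F4. F4 is submitted to a Dakin-type oxidation (mCPBA, CH2Cl2; then KOH, MeOH/H2O) to give 3-(benzyloxy)-4,5-dimethoxyphenol F5. F5 is methylated (MeI, K2CO3, acetone) to 1-(benzyloxy)-2,3,5-trimethoxybenzene F6. F6 is hydrogenolysed (H2, Pd/C, EtOAc) to 2,3,5-trimethoxyphenol F7, the same compound as A6. F7 is acylated ortho to the hydroxyl group (AcOH, BF3·OEt2, 80 °C) to give 3. Here the free oxygen is fixed by the starting material and not by a selective ether cleavage.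

Step 2. The most likely failures are O-methylation of the phenol by the amide acetal competing with condensation at the hindered, hydrogen-bonded acetyl group, and hydrolytic opening of ring C with loss of the C2 carbon during the acid stage or work-up.

The fallback sets out from 3 and comes back to the route at 5. Compound 3 is formylated at the methyl group by Claisen condensation with ethyl formate (NaH, THF, 0 °C to rt), giving after acidification the cyclic hemiacetal 2-hydroxy-5,7,8-trimethoxychroman-4-one F8 (racemic). F8 is dehydrated (cat. H2SO4, AcOH, 60 °C) to 5. This brings in C2 as a formyl group through the ketone enolate and avoids the methylating acetal.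

## Further compounds

F1 | step 3 | (2,3,4,5-tetramethoxyphenyl)boronic acid | COc1cc(B(O)O)c(OC)c(OC)c1OC
F2 | step 3 | 5,7,8-trimethoxy-2-(2,3,4,5-tetramethoxyphenyl)chroman-4-one (racemic) | COc1cc(C2CC(=O)c3c(OC)cc(OC)c(OC)c3O2)c(OC)c(OC)c1OC
F3 | step 1 | 3-hydroxy-4,5-dimethoxybenzaldehyde | COc1cc(C=O)cc(O)c1OC
F4 | step 1 | 3-(benzyloxy)-4,5-dimethoxybenzaldehyde | COc1cc(C=O)cc(OCc2ccccc2)c1OC
F5 | step 1 | 3-(benzyloxy)-4,5-dimethoxyphenol | COc1cc(O)cc(OCc2ccccc2)c1OC
F6 | step 1 | 1-(benzyloxy)-2,3,5-trimethoxybenzene | COc1cc(OC)cc(OCc2ccccc2)c1OC
F7 | step 1 | 2,3,5-trimethoxyphenol | COc1cc(O)c(OC)c(OC)c1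
F8 | step 2 | 2-hydroxy-5,7,8-trimethoxychroman-4-one (racemic hemiacetal) | O=C1CC(O)Oc2c(OC)c(OC)cc(OC)c12
A1 | alternative 1 | 2,3,4,5-tetramethoxybenzaldehyde | COc1cc(C=O)c(OC)c(OC)c1OC
A2 | alternative 1 | (E)-1-(2-hydroxy-3,4,6-trimethoxyphenyl)-3-(2,3,4,5-tetramethoxyphenyl)prop-2-en-1-one | COc1cc(/C=C/C(=O)c2c(OC)cc(OC)c(OC)c2O)c(OC)c(OC)c1OC
A3 | alternative 2 | 2-iodo-3,5,6-trimethoxyphenol | Oc1c(I)c(OC)cc(OC)c1OC
A4 | alternative 2 | 1-ethynyl-2,3,4,5-tetramethoxybenzene | C#Cc1cc(OC)c(OC)c(OC)c1OC
A5 | alternative 2 | 1-(2-hydroxy-3,4,6-trimethoxyphenyl)-3-(2,3,4,5-tetramethoxyphenyl)prop-2-yn-1-one | O=C(C#Cc1cc(OC)c(OC)c(OC)c1OC)c1c(OC)cc(OC)c(OC)c1O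
A6 | alternative 2 | 2,3,5-trimethoxyphenol | COc1cc(O)c(OC)c(OC)c1
A7 | alternative 3 | ethyl 3-(2,3,4,5-tetramethoxyphenyl)propiolate | CCOC(=O)C#Cc1cc(OC)c(OC)c(OC)c1OC
A8 | alternative 3 | 3-(2,3,4,5-tetramethoxyphenyl)-3-(2,3,5-trimethoxyphenoxy)acrylic acid (E/Z mixture) | OC(=O)C=C(Oc1cc(OC)cc(OC)c1OC)c1cc(OC)c(OC)c(OC)c1OC
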